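**Plan**
1. Disconnections: the four phenols are unmasked last. Ring C is cut at C4–C4a (Friedel–Crafts acylation) and at O1–C2 (phenoxide addition to ethyl phenylpropiolate). Ring A is cut at C8–C8a, C6–C7 and C4a–C8a.
2. Enabling feature: ring A is a phloroglucinol whose benzyl-bearing C8 lies between the oxygenated C7 and C8a, with the C5 oxygen para to C8. A benzyl-substituted siloxyalkyne (C7, C8) and the vinylketene from 3-ethoxycyclobutenone (C8a, C4a, C5, C6) assemble exactly this pattern and leave the oxygens as OH, OSi and OEt.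
3. Forward order: acid 1 → ester 2 → siloxyalkyne 5 (one-carbon homologation); ring A by benzannulation with 6; ring C by oxa-Michael addition to 12, hydrolysis and acylative closure; BBr3 last. The catechol ring and ring B arrive with 1 and 12.
4. O7 and O1 are related by the local mirror through C8 and C5, and C8 is blocked, so ring C can close only to the 8-benzyl flavone.
5. Stereochemistry: the target has no stereocentre and no stereogenic double bond. The enol ether geometry of 13 and 14 is the only stereo-element on the way and is erased on ring closure.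

Key step: step 3

Remark: 13 and 14 are drawn as the Z isomers expected from anti addition; the E isomers would serve equally, because the double bond isomerises under the acidic ring closure.

Step 1
Reactants: 1 (2,3-dimethoxyphenyl)acetic acid
Product: 2 ethyl (2,3-dimethoxyphenyl)acetate
Conditions: EtOH, H2SO4 (cat.), reflux
Reagents that add atoms: ethanol, CCO
Why: Fischer esterification of an unhindered arylacetic acid in excess ethanol is driven to completion by mass action and touches neither aryl ether.

Step 2
Reactants: 2 ethyl (2,3-dimethoxyphenyl)acetate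
Product: 5 triisopropyl{[3-(2,3-dimethoxyphenyl)prop-1-yn-1-yl]oxy}silane, via lithium dibromoenolate 3 (not isolated), via lithium ynolate 4 (not isolated)
Conditions: CH2Br2, lithium 2,2,6,6-tetramethylpiperidide, THF, −78 °C; add 2; LiN(SiMe3)2, −78 → −20 °C; n-BuLi, −78 °C → rt; i-Pr3SiCl, −78 → 0 °C
Reagents that add atoms: dibromomethane, BrCBr; triisopropylsilyl chloride, CC(C)[Si](Cl)(C(C)C)C(C)C
Why: Kowalski ester homologation stopped at the ynolate: dibromomethyllithium adds to the ester carbonyl at −78 °C, the released dibromoketone is deprotonated to 3, bromine–lithium exchange triggers 1,2-shift of the arylmethyl group with loss of LiBr to give 4, and the bulky silyl chloride traps the ynolate on oxygen as an isolable silyl ynol ether.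

Step 3
Reactants: 5 triisopropyl{[3-(2,3-dimethoxyphenyl)prop-1-yn-1-yl]oxy}silane; 6 3-ethoxycyclobut-2-en-1-one
Product: 11 2-(2,3-dimethoxybenzyl)-5-ethoxy-3-(triisopropylsilyloxy)phenol, via ethoxyvinylketene 7 (not isolated), via vinylcyclobutenone 8 (not isolated), via dienylketene 9 (not isolated), via cyclohexadienone 10 (not isolated)
Conditions: PhMe, 80 °C then 110 °C (5 in slight excess)
Reagents that add atoms: none
Why: Heating opens 6 by 4π electrocyclic cleavage of its C1–C4 bond to vinylketene 7, whose ketene C=C adds to the siloxyalkyne in a [2+2] cycloaddition to give 8; 8 reopens (4π) to dienylketene 9, which closes to cyclohexadienone 10 and tautomerises to phenol 11. This is the Danheiser benzannulation in its siloxyalkyne form, with the ethoxy group of the cyclobutenone carried along as a spectator that ends on C5. Ring A is closed by thermal disrotatory 6π electrocyclisation of 9 (C4a–C8a), after the [2+2] step has made C8–C8a and C6–C7; the four-membered ring of 8 is only a relay. No stereocentre results, since the sp3 carbon of 8 and of 10 is lost on ring opening and aromatisation. The step needs regiocontrol in the ketene–alkyne union, and the siloxy oxygen supplies it by making the benzyl-bearing alkyne carbon the nucleophile that attacks the ketene carbonyl carbon, which places the benzyl group between the new hydroxyl and the silyl ether. It also needs the vinyl group of 8 to turn inward on ring opening, which is secured because that opening is reversible at 80–110 °C and only the isomer able to cyclise is drained irreversibly to the arene.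

Step 4
Reactants: 11 2-(2,3-dimethoxybenzyl)-5-ethoxy-3-(triisopropylsilyloxy)phenol; 12 ethyl 3-phenylprop-2-ynoate
Product: 13 ethyl (2Z)-3-[2-(2,3-dimethoxybenzyl)-5-ethoxy-3-(triisopropylsilyloxy)phenoxy]-3-phenylprop-2-enoate
Conditions: K2CO3 (0.3 equiv), dry DMF, 60 °C
Reagents that add atoms: none
Why: Base-mediated oxa-Michael addition (first stage of the Ruhemann flavone synthesis), in which the single free hydroxyl of 11 adds as its phenoxide to the β-carbon of the ynoate in anti fashion while anhydrous carbonate leaves the hindered aryl silyl ether untouched, and even silyl transfer to the other flanking oxygen would lead to the same flavone by the local symmetry of ring A.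

Step 5
Reactants: 13 ethyl (2Z)-3-[2-(2,3-dimethoxybenzyl)-5-ethoxy-3-(triisopropylsilyloxy)phenoxy]-3-phenylprop-2-enoate
Product: 14 (2Z)-3-[2-(2,3-dimethoxybenzyl)-5-ethoxy-3-hydroxyphenoxy]-3-phenylprop-2-enoic acid
Conditions: KOH, EtOH/H2O, 70 °C; then 1 M HCl, 0 °C, pH 3
Reagents that add atoms: potassium hydroxide, [K+].[OH-]
Why: Saponification of the ester and hydroxide attack at silicon with phenoxide as leaving group (aryl silyl ethers are base-labile) should occur in one operation, the electron-rich aryloxide being too poor a leaving group for addition–elimination at the β-carbon to compete.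

Step 6
Reactants: 14 (2Z)-3-[2-(2,3-dimethoxybenzyl)-5-ethoxy-3-hydroxyphenoxy]-3-phenylprop-2-enoic acid
Product: 15 8-(2,3-dimethoxybenzyl)-5-ethoxy-7-hydroxy-2-phenyl-4H-chromen-4-one
Conditions: P4O10/MeSO3H (Eaton's reagent), rt → 40 °C
Reagents that add atoms: none
Why: Intramolecular Friedel–Crafts acylation (second stage of the Ruhemann synthesis) under conditions that tolerate free phloroglucinol-type phenols, in which the tethered acylium equivalent can reach only C4a, a carbon activated by three oxygens, and E/Z isomers interconvert by protonation at the α-carbon.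

Step 7
Reactants: 15 8-(2,3-dimethoxybenzyl)-5-ethoxy-7-hydroxy-2-phenyl-4H-chromen-4-one
Product: 16 8-(2,3-dihydroxybenzyl)-5,7-dihydroxy-2-phenyl-4H-chromen-4-one
Conditions: BBr3 (excess), CH2Cl2, −78 °C → rt; MeOH then H2O
Reagents that add atoms: none
Why: BBr3 dealkylation of aryl ethers by Lewis acid complexation and bromide attack at the alkyl carbon should remove both methyl groups and the ethyl group, the latter assisted by chelation to the C4 carbonyl, while the flavone core is inert to the reagent.

**Compound list**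
1 | (2,3-dimethoxyphenyl)acetic acid | COc1cccc(CC(=O)O)c1OC | starting material
2 | ethyl (2,3-dimethoxyphenyl)acetate | CCOC(=O)Cc1cccc(OC)c1OC | intermediate
3 | lithium 1,1-dibromo-3-(2,3-dimethoxyphenyl)prop-1-en-2-olate | [Li+].[O-]C(Cc1cccc(OC)c1OC)=C(Br)Br | intermediate
4 | lithium 3-(2,3-dimethoxyphenyl)prop-1-yn-1-olate | [Li+].[O-]C#CCc1cccc(OC)c1OC | intermediate
5 | triisopropyl{[3-(2,3-dimethoxyphenyl)prop-1-yn-1-yl]oxy}silane | COc1cccc(CC#CO[Si](C(C)C)(C(C)C)C(C)C)c1OC | intermediate
6 | 3-ethoxycyclobut-2-en-1-one | CCOC1=CC(=O)C1 | starting material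
7 | 3-ethoxybuta-1,3-dien-1-one (ethoxyvinylketene) | CCOC(=C)C=C=O | intermediate
8 | 2-(2,3-dimethoxybenzyl)-4-(1-ethoxyethenyl)-3-(triisopropylsilyloxy)cyclobut-2-en-1-one (racemic) | CCOC(=C)C1C(=O)C(Cc2cccc(OC)c2OC)=C1O[Si](C(C)C)(C(C)C)C(C)C | intermediate
9 | (3E)-2-(2,3-dimethoxybenzyl)-5-ethoxy-3-(triisopropylsilyloxy)hexa-1,3,5-trien-1-one | O=C=C(Cc1cccc(OC)c1OC)/C(O[Si](C(C)C)(C(C)C)C(C)C)=C\C(=C)OCC | intermediate
10 | 2-(2,3-dimethoxybenzyl)-5-ethoxy-3-(triisopropylsilyloxy)cyclohexa-2,4-dien-1-one | CCOC1=CC(O[Si](C(C)C)(C(C)C)C(C)C)=C(Cc2cccc(OC)c2OC)C(=O)C1 | intermediate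
11 | 2-(2,3-dimethoxybenzyl)-5-ethoxy-3-(triisopropylsilyloxy)phenol | CCOc1cc(O)c(Cc2cccc(OC)c2OC)c(O[Si](C(C)C)(C(C)C)C(C)C)c1 | intermediate
12 | ethyl 3-phenylprop-2-ynoate (ethyl phenylpropiolate) | CCOC(=O)C#Cc1ccccc1 | starting material
13 | ethyl (2Z)-3-[2-(2,3-dimethoxybenzyl)-5-ethoxy-3-(triisopropylsilyloxy)phenoxy]-3-phenylprop-2-enoate | CCOC(=O)/C=C(/c1ccccc1)Oc1cc(OCC)cc(O[Si](C(C)C)(C(C)C)C(C)C)c1Cc1cccc(OC)c1OC | intermediate
14 | (2Z)-3-[2-(2,3-dimethoxybenzyl)-5-ethoxy-3-hydroxyphenoxy]-3-phenylprop-2-enoic acid | OC(=O)/C=C(/c1ccccc1)Oc1cc(OCC)cc(O)c1Cc1cccc(OC)c1OC | intermediate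
15 | 8-(2,3-dimethoxybenzyl)-5-ethoxy-7-hydroxy-2-phenyl-4H-chromen-4-one | CCOc1cc(O)c(Cc2cccc(OC)c2OC)c2oc(-c3ccccc3)cc(=O)c12 | intermediate
16 | 8-(2,3-dihydroxybenzyl)-5,7-dihydroxy-2-phenyl-4H-chromen-4-one | O=c1cc(-c2ccccc2)oc2c(Cc3cccc(O)c3O)c(O)cc(O)c12 | target

Total step count: 7
Longest linear sequence: 7 steps (1 → 16); 6 and 12 are purchased.

**Steps most likely to fail**

Step 3. The vinylogous-ester cyclobutenone 6 may open only slowly, so that at the temperature required ketene 7 is lost to self-condensation, or acylates the phenol already formed, before it meets 5. The fallback sets out from 5 and comes back at 11, generating the same ketene without heat. Commercial ethyl (E)-3-ethoxybut-2-enoate is saponified (NaOH, aq. EtOH; then HCl) to (E)-3-ethoxybut-2-enoic acid F1, and oxalyl chloride (cat. DMF, CH2Cl2) turns this into (E)-3-ethoxybut-2-enoyl chloride F2. Slow addition of F2 to 5 and Et3N in toluene at room temperature should give 7 by 1,4-dehydrochlorination (γ-deprotonation) in the presence of the alkyne, a known way to vinylketenes for siloxyalkyne cycloadditions. The [2+2] adduct 8 would then form at ambient temperature and be warmed in toluene to 11 through 9 and 10.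

Step 2. Proton transfer from the acidic benzylic α-position of 2 to dibromomethyllithium or to the amide bases may outrun carbonyl addition and return ester enolate. The fallback sets out from 2 and comes back at 5 by oxidising an acetylide instead of rearranging a carbenoid. i-Bu2AlH (CH2Cl2, −78 °C) reduces 2 to (2,3-dimethoxyphenyl)acetaldehyde F3, which is homologated without purification by the Ohira–Bestmann reagent (dimethyl (1-diazo-2-oxopropyl)phosphonate, K2CO3, MeOH, 0 °C) to 1,2-dimethoxy-3-(prop-2-yn-1-yl)benzene F4. n-BuLi (THF, −78 °C) gives lithium 3-(2,3-dimethoxyphenyl)prop-1-yn-1-ide F5. Oxidation of this acetylide with LiOO-t-Bu (from t-BuOOH and LiN(SiMe3)2, −78 → 0 °C), a known route to ynolates, should give 4, which i-Pr3SiCl silylates to 5.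

Step 6. In the strongly acidic medium, protonation of the enol ether with cleavage of the aryloxy–vinyl bond, or ipso-protonation of ring A with loss of the stabilised dimethoxybenzyl cation, may compete with acylation. The fallback sets out from 11 and comes back at 15 without strong acid, bypassing steps 4 and 5. Iodination of 11 (N-iodosuccinimide, CH2Cl2, 0 °C; the bulky silyl ether screens the other open position) gives 2-(2,3-dimethoxybenzyl)-5-ethoxy-6-iodo-3-(triisopropylsilyloxy)phenol F6. Carbonylative Sonogashira coupling with phenylacetylene (CO 1 atm, PdCl2(PPh3)2, Et2NH, DMF, 80 °C) gives 1-[3-(2,3-dimethoxybenzyl)-6-ethoxy-2-hydroxy-4-(triisopropylsilyloxy)phenyl]-3-phenylprop-2-yn-1-one F7. F7 should cyclise in the flask by amine-mediated 6-endo oxa-Michael addition to 8-(2,3-dimethoxybenzyl)-5-ethoxy-2-phenyl-7-(triisopropylsilyloxy)-4H-chromen-4-one F8. Bu4NF (THF, 0 °C) then removes the silyl group to give 15.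

**Further compounds**
F1 | step 3 | (E)-3-ethoxybut-2-enoic acid | CCO/C(C)=C/C(=O)O
F2 | step 3 | (E)-3-ethoxybut-2-enoyl chloride | CCO/C(C)=C/C(=O)Cl
F3 | step 2 | (2,3-dimethoxyphenyl)acetaldehyde | COc1cccc(CC=O)c1OC
F4 | step 2 | 1,2-dimethoxy-3-(prop-2-yn-1-yl)benzene | COc1cccc(CC#C)c1OC
F5 | step 2 | lithium 3-(2,3-dimethoxyphenyl)prop-1-yn-1-ide | [Li+].[C-]#CCc1cccc(OC)c1OC
F6 | step 6 | 2-(2,3-dimethoxybenzyl)-5-ethoxy-6-iodo-3-(triisopropylsilyloxy)phenol | CCOc1cc(O[Si](C(C)C)(C(C)C)C(C)C)c(Cc2cccc(OC)c2OC)c(O)c1I
F7 | step 6 | 1-[3-(2,3-dimethoxybenzyl)-6-ethoxy-2-hydroxy-4-(triisopropylsilyloxy)phenyl]-3-phenylprop-2-yn-1-one | CCOc1cc(O[Si](C(C)C)(C(C)C)C(C)C)c(Cc2cccc(OC)c2OC)c(O)c1C(=O)C#Cc1ccccc1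
F8 | step 6 | 8-(2,3-dimethoxybenzyl)-5-ethoxy-2-phenyl-7-(triisopropylsilyloxy)-4H-chromen-4-one | CCOc1cc(O[Si](C(C)C)(C(C)C)C(C)C)c(Cc2cccc(OC)c2OC)c2oc(-c3ccccc3)cc(=O)c12
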